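Start from a leftover: how much substrate still stands at the end of the run? Substrate left over has made no target, and that amount rests on two times, the length of the run and the substrate's life at the flask's temperature.

all flasks: substrate 20 mM

|  | first nucleophile | second nucleophile | temperature | remark | time |
|---|---|---|---|---|---|
| teal | 9.5 mM | 30 mM (in portions, 3) | −30 °C | run made earlier; portions every 10 s |  |
| violet | 38 mM | 30 mM (in portions, 3) | 20 °C | run made earlier; portions every 10 s |  |
| south | 19.0 mM | 30.0 mM (in portions, 3) | 5 °C | the portions of second nucleophile follow each other after 10 s, the first at the start | 50 min |
| west | 19.0 mM | 30.0 mM (in portions, 3) | 65 °C | the portions of second nucleophile follow each other after 10 s, the first at the start | 50 min |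
| south-west | 19.0 mM | 30.0 mM (in portions, 3) | 35 °C | the portions of second nucleophile follow each other after 10 s, the first at the start | 50 min |
| south-east | 19.0 mM | 30.0 mM (in portions, 3) | −25 °C | the portions of second nucleophile follow each other after 10 s, the first at the start | 50 min |

- teal (time / min: target / %, substrate / %): 25.0: 1, 101; 60.0: 3, 97; 120: 2, 100; 300: 0, 102
- violet (time / min: target / %, substrate / %): 3.00: 6, 90; 10.0: 17, 69; 15.0: 21, 59; 25.0: 26, 34

(readings scatter by 1.5 percentage points)

- the flask that comes out highest in amount of target, in percent of the substrate charged, or "all alike" when all lie within 1.5 percentage points (south / west / south-west / south-east / all alike)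
- target at the end, in percent of the substrate charged, south
- target at the end, in percent of the substrate charged, west
- target at the end, in percent of the substrate charged, south-west
- target at the end, in percent of the substrate charged, south-east

1. In violet the substrate was down to 59 % at 15.0 min. If you treat the loss as first-order, that reading gives a life of 28.4 min, the time in which the amount falls by the factor e.

2. Teal's lowest substrate reading is 97 %, and teal ran to 300 min. Spread that gap over the whole run as a rough guess, since a reading this close to full scatters by 1.5 percentage points, and the rate in teal is about 1.00 × 10⁻⁴ min⁻¹. On that guess, from teal to violet the rate climbs by a factor of about 352.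

3. My own rough reckoning takes that factor as the value and spreads it evenly over the degrees. Dividing the run by the life at each temperature gives the lives in the run: south 0.303, west 344, south-west 10.2, south-east 0.00899.

4. South and south-east get less than one life, so on this reckoning they should keep most of their substrate, while west and south-west should spend theirs. With teal's substrate readings at 97 % or above, I can't read from teal what heat does to the share becoming target, so I choose south-west, which is cooler than west.

5. The forecast differs and names south, with south 8 %, west 1 %, south-west 4 %, south-east 0.2 %. Of west it says: “target is essentially destroyed”.

6. The flasks give south-west as highest: south 11.0 %, west 15.2 %, south-west 25.6 %, south-east 0.183 %.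

    substrate → intermediate (k = 0.00320 s⁻¹, Ea = 90.0 kJ mol⁻¹)
    first nucleophile + intermediate → target (k = 140 M⁻¹ s⁻¹, Ea = 40.0 kJ mol⁻¹)
    second nucleophile + intermediate → other capture product (k = 11.0 M⁻¹ s⁻¹, Ea = 59.0 kJ mol⁻¹)
    intermediate → solvolysis product (k = 2.90 s⁻¹, Ea = 79.0 kJ mol⁻¹)
    substrate + target → side product (k = 0.120 M⁻¹ s⁻¹, Ea = 55.0 kJ mol⁻¹)
    (constants at 35 °C)

South's 0.303 lives mean 26.1 % conversion, and the flask gives 23.1 %. West and south-west both end with substrate at 0 %, yet west holds less target. The main reason west's own target stays low is solvolysis of the intermediate: without that step west gives 65.8 % instead of 15.2 %.

A flask like south-west kept at 10 °C gets 0.544 lives, which leaves 58.0 % of the substrate. Computed, it keeps 58.2 % and gives 16.2 % of target.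

All runs stem from a simulated flask on assumed constants; the scatter is artificial.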